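The benzene ring is made last. In the chroman, O1 on C8a lies para to the C6 hydroxyl, C8 bears a methyl and C4a bears the pyran carbon C4. Such a hydroquinone monoether is the natural output of a Dötz benzannulation. The precursor is a pentacarbonylchromium isopropenylcarbene. Its alkoxy group is the enantiopure tertiary carbinol (future C2, set by Sharpless epoxidation of geraniol) carrying a but-3-ynyl arm. Gentle heating should form C4a–C8a, C5–C6 and C6–C7 in one operation. This closes the dihydropyran and the benzene ring while O1–C2 stays intact. The C6'–C12' unit, with C9' set by Keck allylation, is attached afterwards by allylic sulfone alkylation.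

Key step: step 6

Remark on the chemistry: side-chain locants C1'–C12' run outward from C2. The SMILES is read as 2R, 9'R, 3'E, 7'E. C6' in 30 is a transient stereocentre that step 16 erases.

Step 1
Reactants: 1 geraniol
Product: 2 (2R,3R)-2,3-epoxygeraniol
Conditions: Ti(OiPr)4 (5 mol %), D-(−)-diethyl tartrate (7 mol %), t-BuOOH, 4 Å MS, CH2Cl2, −20 °C
Reagents that add atoms: tert-butyl hydroperoxide, CC(C)(C)OO
Why: Katsuki–Sharpless asymmetric epoxidation touches only the allylic C2=C3 alkene, and the D-(−)-tartrate catalyst should give the (2R,3R)-epoxide, whose tertiary C–O bond becomes O1–C2 of the chroman and is kept to the end.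

Step 2
Reactants: 2 (2R,3R)-2,3-epoxygeraniol; 3 (trimethylsilyl)acetylene
Product: 6 trimethyl{3-[(2R,3R)-3-methyl-3-(4-methylpent-3-enyl)oxiran-2-yl]prop-1-ynyl}silane, via epoxygeranyl triflate 4 (not isolated), via lithium trimethylsilylacetylide 5 (not isolated)
Conditions: 2, Tf2O, 2,6-lutidine, CH2Cl2, −78 °C, cold aqueous wash; 3, n-BuLi, THF, −78 °C; crude 4 added, DMPU, −78 → −20 °C
Reagents that add atoms: none
Why: SN2 alkynylation of a primary epoxy triflate by a lithium acetylide is much faster than epoxide opening, and keeping the tertiary oxygen locked in the oxirane excludes the oxetane closure open to a free γ-alkoxide.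

Step 3
Reactants: 6 silylated epoxy alkyne
Product: 8 (5R)-5,9-dimethyldec-8-en-1-yn-5-ol, via silylated alkynol 7 (not isolated)
Conditions: LiEt3BH, THF, 0 °C → rt; then MeOH, K2CO3 (cat.), rt
Reagents that add atoms: none
Why: Hydride opening of a trisubstituted epoxide is an SN2 attack at the less substituted carbon, so the tertiary C–O bond and its configuration stay, and base-catalysed methanolysis then removes the C-silyl group.

Step 4
Reactants: 9 2-bromopropene; 10 chromium hexacarbonyl
Product: 13 tetramethylammonium pentacarbonyl(2-methyl-1-oxidoprop-2-enylidene)chromate, via isopropenyllithium 11 (not isolated), via lithium acylchromate 12 (not isolated)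
Conditions: 9, t-BuLi (2 equiv), Et2O, −78 °C; Cr(CO)6, −78 °C → rt; Me4NBr, degassed H2O
Reagents that add atoms: tetramethylammonium bromide, C[N+](C)(C)C.[Br-]
Why: This is the first half of the Fischer carbene synthesis, in which halogen–lithium exchange and addition of the vinyllithium to a CO ligand give the acylchromate, stored as its robust ammonium salt.

Step 5
Reactants: 13 tetramethylammonium acylchromate; 8 (5R)-5,9-dimethyldec-8-en-1-yn-5-ol
Product: 16 pentacarbonyl{1-[(5R)-5,9-dimethyldec-8-en-1-yn-5-yloxy]-2-methylprop-2-enylidene}chromium, via pivaloyloxycarbene complex 14 (not isolated), via lithium alkoxide 15 (not isolated)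
Conditions: 13 (2 equiv), t-BuCOCl, CH2Cl2, −40 °C; 8, n-BuLi (1.0 equiv), THF, −78 °C, cannulated in; −78 → −30 °C; cold filtration through neutral Al2O3 (pentane), used at once
Reagents that add atoms: none
Why: Proposed new method: acylation of 13 gives the carbene analogue of a mixed anhydride, whose carbene carbon is by far the most electrophilic site while the pivaloyl C=O is shielded by its tert-butyl group; the hard lithium alkoxide 15 should therefore add there at low temperature and expel pivalate (addition–elimination) under acid-free conditions, without touching the C2–O bond, so C2 keeps its configuration; the closest known reaction type is the alcoholysis of acyloxycarbene chromium complexes by primary and hindered secondary alcohols, and its ester counterpart is the acylation of lithium tert-alkoxides by acid chlorides.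

Step 6
Reactants: 16 tertiary alkoxy(isopropenyl)carbene complex
Product: 18 (2R)-2,8-dimethyl-2-(4-methylpent-3-enyl)chroman-6-ol, via arene tricarbonylchromium complex 17 (not isolated)
Conditions: t-BuOMe (0.005 M), 2,6-di-tert-butyl-4-methylpyridine (0.2 equiv), 50 °C, Ar; then air, Et2O, daylight, rt
Reagents that add atoms: none
Why: Loss of a cis-CO ligand from 16 lets the tethered C4a≡C5 triple bond bind and insert into Cr=C8a (C4a–C8a), the new vinylcarbene at C5 picks up a CO ligand (C5–C6) to give a chromium-bound dienylketene, 6π-electrocyclisation joins C6 to C7, and enolisation leaves the phenol as its Cr(CO)3 complex 17, which air strips of metal (stronger oxidants such as (NH4)2Ce(NO3)6 are avoided because they would take a 6-chromanol on to the quinone). The closest known reaction type is the intramolecular Dötz benzannulation of alkoxycarbene complexes of zerovalent chromium that carry the alkyne on the carbene oxygen. The dihydropyran closes during the insertion in a 6-exo-dig sense, favoured by the gem-disubstitution at C2, and the benzene ring closes by electrocyclisation of the s-cis dienylketene. No stereocentre is formed: C2 only rides along because O1–C2 is never broken, and the apolar, base-buffered medium at moderate temperature is chosen so that this tertiary C–O bond does not ionise. The step needs the regiochemistry opposite to the usual bias of terminal alkynes (substituted carbon next to C8a), and the three-carbon C2–C3–C4 tether enforces it while also holding C5 and the isopropenyl group cis on C4a=C8a, as ring closure requires. It also needs the alkyne to win over the equally distant C3'=C4' alkene, which the much stronger binding of a terminal alkyne than of a trisubstituted alkene to the unsaturated Cr(CO)4 carbene should secure, while high dilution holds back intermolecular insertion.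

Step 7
Reactants: 18 chromanol
Product: 19 tert-butyl{[(2R)-2,8-dimethyl-2-(4-methylpent-3-enyl)chroman-6-yl]oxy}dimethylsilane
Conditions: TBSCl, imidazole, DMF, rt
Reagents that add atoms: tert-butyldimethylsilyl chloride, CC(C)(C)[Si](C)(C)Cl
Why: Standard imidazole-promoted silylation of the only hydroxyl masks the oxidation-prone phenol before the oxidative and carbanion steps.

Step 8
Reactants: 19 silylated chromanol
Product: 20 (2E)-5-[(2R)-6-(tert-butyldimethylsilyloxy)-2,8-dimethylchroman-2-yl]-2-methylpent-2-en-1-ol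
Conditions: SeO2 (0.3 equiv), t-BuOOH, salicylic acid (cat.), CH2Cl2, 0 °C → rt
Reagents that add atoms: tert-butyl hydroperoxide, CC(C)(C)OO
Why: In the SeO2-catalysed allylic hydroxylation (ene reaction, then [2,3]-sigmatropic shift) oxygen goes to the (E)-methyl of a gem-dimethyl alkene, which is the only alkene present and thereby becomes C5'.

Step 9
Reactants: 20 allylic alcohol
Product: 21 {[(2R)-2-[(3E)-5-bromo-4-methylpent-3-enyl]-2,8-dimethylchroman-6-yl]oxy}(tert-butyl)dimethylsilane
Conditions: CBr4, PPh3, CH2Cl2, −20 → 0 °C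
Reagents that add atoms: carbon tetrabromide, BrC(Br)(Br)Br
Why: The Appel reaction converts a primary allylic alcohol into the bromide under neutral conditions without allylic shift or loss of alkene geometry, and the aryl silyl ether is inert to it.

Step 10
Reactants: 22 prenyl bromide; 23 sodium benzenesulfinate
Product: 24 (3-methylbut-2-enyl) phenyl sulfone
Conditions: DMF, rt
Reagents that add atoms: none
Why: Sulfinate anions are alkylated at sulfur by primary allylic halides in a plain SN2 reaction.

Step 11
Reactants: 24 prenyl phenyl sulfone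
Product: 25 (2E)-2-methyl-4-(phenylsulfonyl)but-2-enal
Conditions: SeO2 (1.1 equiv), 1,4-dioxane, 80 °C
Reagents that add atoms: selenium dioxide, O=[Se]=O
Why: Riley-type SeO2 oxidation attacks the (E)-methyl group of the trisubstituted alkene and, with stoichiometric oxidant and heat, runs through to the conjugated (E)-enal.

Step 12
Reactants: 25 sulfonyl enal
Product: 26 (2E,4R)-3-methyl-1-(phenylsulfonyl)hepta-2,6-dien-4-ol
Conditions: allylSnBu3, Ti(OiPr)4 (10 mol %), (R)-BINOL (20 mol %), 4 Å MS, CH2Cl2, −20 °C
Reagents that add atoms: allyltributylstannane, C=CC[Sn](CCCC)(CCCC)CCCC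
Why: The Keck asymmetric allylation works well on α-methyl enals, the (R)-BINOL–titanium catalyst should direct allyl to the face that gives the (R)-carbinol (future C9'), and the non-basic medium spares the acidic CH2 next to sulfur.

Step 13
Reactants: 26 homoallylic alcohol
Product: 27 tert-butyldimethyl{[(2E,4R)-3-methyl-1-(phenylsulfonyl)hepta-2,6-dien-4-yl]oxy}silane
Conditions: TBSCl, imidazole, DMAP (cat.), DMF, rt
Reagents that add atoms: tert-butyldimethylsilyl chloride, CC(C)(C)[Si](C)(C)Cl
Why: Routine silylation removes the acidic OH before the carbanion step and leaves the stereocentre untouched.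

Step 14
Reactants: 27 silyl ether
Product: 28 tert-butyl{[(2E,4R)-3,7-dimethyl-1-(phenylsulfonyl)octa-2,6-dien-4-yl]oxy}dimethylsilane
Conditions: second-generation Grubbs catalyst RuCl2(=CHPh)(PCy3)(H2IMes) (5 mol %), 2-methylbut-2-ene (excess), CH2Cl2, 35 °C
Reagents that add atoms: 2-methylbut-2-ene, CC=C(C)C
Why: Olefin cross metathesis with 2-methylbut-2-ene caps a terminal vinyl group as a prenyl group, while the hindered trisubstituted C7'=C8' alkene stays out of the catalytic cycle.

Step 15
Reactants: 28 C6'–C12' sulfone; 21 allylic bromide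
Product: 30 bis-silylated 6'-(phenylsulfonyl)sargachromanol C (both C6' epimers), via lithiated sulfone 29 (not isolated)
Conditions: 28, n-BuLi, THF, −78 °C; then 21, −78 → −50 °C
Reagents that add atoms: none
Why: Alkylation of an α-lithiated allylic sulfone by a primary allylic bromide is the classical head-to-tail terpenoid coupling, it occurs at the α-carbon by SN2 to form C5'–C6', and low temperature keeps the poor silyloxide leaving group at C9' in place.

Step 16
Reactants: 30 coupled sulfone
Product: 31 bis(tert-butyldimethylsilyl) ether of sargachromanol C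
Conditions: PdCl2(dppp) (5 mol %), LiEt3BH, THF, 0 °C
Reagents that add atoms: none
Why: In the palladium-catalysed hydride desulfonylation of allylic sulfones, zerovalent palladium ionises C6'–S to a π-allyl complex and hydride enters at the less substituted terminus C6', so the (E)-C7'=C8' alkene stays where it is and no allyl anion arises that could expel the C9' silyloxide.

Step 17
Reactants: 31 bis-silyl ether
Product: 32 sargachromanol C
Conditions: TBAF, THF, 0 °C → rt
Reagents that add atoms: none
Why: Fluoride-induced desilylation cleaves the aryl and the allylic silyl ether together under conditions that affect neither stereocentre nor any alkene.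

Compound list
1 | geraniol | CC(C)=CCC/C(C)=C/CO | starting material
2 | (2R,3R)-2,3-epoxygeraniol | CC(C)=CCC[C@@]1(C)O[C@@H]1CO | intermediate
3 | (trimethylsilyl)acetylene | C#C[Si](C)(C)C | starting material
4 | [(2R,3R)-3-methyl-3-(4-methylpent-3-enyl)oxiran-2-yl]methyl trifluoromethanesulfonate | CC(C)=CCC[C@@]1(C)O[C@@H]1COS(=O)(=O)C(F)(F)F | intermediate
5 | lithium trimethylsilylacetylide | [Li]C#C[Si](C)(C)C | intermediate
6 | trimethyl{3-[(2R,3R)-3-methyl-3-(4-methylpent-3-enyl)oxiran-2-yl]prop-1-ynyl}silane | CC(C)=CCC[C@@]1(C)O[C@@H]1CC#C[Si](C)(C)C | intermediate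
7 | (5R)-5,9-dimethyl-1-(trimethylsilyl)dec-8-en-1-yn-5-ol | CC(C)=CCC[C@@](C)(O)CCC#C[Si](C)(C)C | intermediate
8 | (5R)-5,9-dimethyldec-8-en-1-yn-5-ol | CC(C)=CCC[C@@](C)(O)CCC#C | intermediate
9 | 2-bromopropene | C=C(C)Br | starting material
10 | chromium hexacarbonyl | O=C=[Cr](=C=O)(=C=O)(=C=O)(=C=O)=C=O | starting material
11 | isopropenyllithium | [Li]C(C)=C | intermediate
12 | lithium pentacarbonyl(2-methyl-1-oxidoprop-2-enylidene)chromate | [Li+].C=C(C)C([O-])=[Cr](=C=O)(=C=O)(=C=O)(=C=O)=C=O | intermediate
13 | tetramethylammonium pentacarbonyl(2-methyl-1-oxidoprop-2-enylidene)chromate | C[N+](C)(C)C.C=C(C)C([O-])=[Cr](=C=O)(=C=O)(=C=O)(=C=O)=C=O | intermediate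
14 | pentacarbonyl[2-methyl-1-(pivaloyloxy)prop-2-enylidene]chromium | C=C(C)C(OC(=O)C(C)(C)C)=[Cr](=C=O)(=C=O)(=C=O)(=C=O)=C=O | intermediate
15 | lithium (5R)-5,9-dimethyldec-8-en-1-yn-5-olate | [Li+].CC(C)=CCC[C@@](C)([O-])CCC#C | intermediate
16 | pentacarbonyl{1-[(5R)-5,9-dimethyldec-8-en-1-yn-5-yloxy]-2-methylprop-2-enylidene}chromium | C=C(C)C(O[C@@](C)(CCC#C)CCC=C(C)C)=[Cr](=C=O)(=C=O)(=C=O)(=C=O)=C=O | intermediate
17 | tricarbonyl[η6-(2R)-2,8-dimethyl-2-(4-methylpent-3-enyl)chroman-6-ol]chromium (both faces; η6 bond not drawn) | CC(C)=CCC[C@]1(C)CCc2cc(O)cc(C)c2O1.O=C=[Cr](=C=O)=C=O | intermediate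
18 | (2R)-2,8-dimethyl-2-(4-methylpent-3-enyl)chroman-6-ol | CC(C)=CCC[C@]1(C)CCc2cc(O)cc(C)c2O1 | intermediate
19 | tert-butyl{[(2R)-2,8-dimethyl-2-(4-methylpent-3-enyl)chroman-6-yl]oxy}dimethylsilane | CC(C)=CCC[C@]1(C)CCc2cc(O[Si](C)(C)C(C)(C)C)cc(C)c2O1 | intermediate
20 | (2E)-5-[(2R)-6-(tert-butyldimethylsilyloxy)-2,8-dimethylchroman-2-yl]-2-methylpent-2-en-1-ol | OC/C(C)=C/CC[C@]1(C)CCc2cc(O[Si](C)(C)C(C)(C)C)cc(C)c2O1 | intermediate
21 | {[(2R)-2-[(3E)-5-bromo-4-methylpent-3-enyl]-2,8-dimethylchroman-6-yl]oxy}(tert-butyl)dimethylsilane | BrC/C(C)=C/CC[C@]1(C)CCc2cc(O[Si](C)(C)C(C)(C)C)cc(C)c2O1 | intermediate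
22 | prenyl bromide (1-bromo-3-methylbut-2-ene) | CC(C)=CCBr | starting material
23 | sodium benzenesulfinate | [Na+].[O-]S(=O)c1ccccc1 | starting material
24 | (3-methylbut-2-enyl) phenyl sulfone | CC(C)=CCS(=O)(=O)c1ccccc1 | intermediate
25 | (2E)-2-methyl-4-(phenylsulfonyl)but-2-enal | O=C/C(C)=C/CS(=O)(=O)c1ccccc1 | intermediate
26 | (2E,4R)-3-methyl-1-(phenylsulfonyl)hepta-2,6-dien-4-ol | C=CC[C@@H](O)/C(C)=C/CS(=O)(=O)c1ccccc1 | intermediate
27 | tert-butyldimethyl{[(2E,4R)-3-methyl-1-(phenylsulfonyl)hepta-2,6-dien-4-yl]oxy}silane | C=CC[C@@H](O[Si](C)(C)C(C)(C)C)/C(C)=C/CS(=O)(=O)c1ccccc1 | intermediate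
28 | tert-butyl{[(2E,4R)-3,7-dimethyl-1-(phenylsulfonyl)octa-2,6-dien-4-yl]oxy}dimethylsilane | CC(C)=CC[C@@H](O[Si](C)(C)C(C)(C)C)/C(C)=C/CS(=O)(=O)c1ccccc1 | intermediate
29 | α-lithiated 28 | CC(C)=CC[C@@H](O[Si](C)(C)C(C)(C)C)/C(C)=C/C([Li])S(=O)(=O)c1ccccc1 | intermediate
30 | (2R)-6-(TBSO)-2-[(3E,7E,9R)-9-(TBSO)-4,8,12-trimethyl-6-(phenylsulfonyl)trideca-3,7,11-trienyl]-2,8-dimethylchroman (C6' epimers) | CC(C)=CC[C@@H](O[Si](C)(C)C(C)(C)C)/C(C)=C/C(C/C(C)=C/CC[C@]1(C)CCc2cc(O[Si](C)(C)C(C)(C)C)cc(C)c2O1)S(=O)(=O)c1ccccc1 | intermediate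
31 | (2R)-6-(TBSO)-2-[(3E,7E,9R)-9-(TBSO)-4,8,12-trimethyltrideca-3,7,11-trienyl]-2,8-dimethylchroman | CC(C)=CC[C@@H](O[Si](C)(C)C(C)(C)C)/C(C)=C/CC/C(C)=C/CC[C@]1(C)CCc2cc(O[Si](C)(C)C(C)(C)C)cc(C)c2O1 | intermediate
32 | sargachromanol C, (2R)-2-[(3E,7E,9R)-9-hydroxy-4,8,12-trimethyltrideca-3,7,11-trienyl]-2,8-dimethylchroman-6-ol | CC(C)=CC[C@@H](O)/C(C)=C/CC/C(C)=C/CC[C@]1(C)CCc2cc(O)cc(C)c2O1 | target

Total step count: 17. Longest linear sequence: 11 steps from geraniol (steps 1, 2, 3, 5, 6, 7, 8, 9, 15, 16, 17).

Steps most likely to fail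

1. Step 5 (bears the label).
- What may go wrong: the hindered alkoxide may add to the carbene carbon more slowly than 14 decays. It may add in a conjugate sense to the isopropenyl group. The tertiary alkyl group may also be lost from 16 during handling.
- Fallback (known chemistry, from 2 back to 19): O1–C8a is made on a finished arene by Buchwald–Hartwig-type intramolecular etherification. This reaction is established for tertiary alcohols, which cannot undergo β-hydride loss.
- Compound 2 is iodinated (I2, PPh3, imidazole) to epoxygeranyl iodide F1. Zinc in ethanol opens it reductively to (R)-linalool F2, with the tertiary C–O bond untouched.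
- Commercial 3-bromo-5-methylphenol is brominated para to the hydroxyl (NBS, MeCN) to 3,4-dibromo-5-methylphenol F3 and silylated to its TBS ether F4.
- 9-BBN (2 equiv) adds only to the vinyl group of F2 to give the B-alkyl borane F5.
- Suzuki–Miyaura coupling (PdCl2(dppf), K3PO4, DMF) should engage the less hindered, less electron-rich C–Br bond of F4 and give the bromoaryl carbinol F6.
- Pd(OAc)2, a bulky di-tert-butyl(biaryl)phosphine and Cs2CO3 in toluene then close the pyran to 19. Any desilylated phenol re-enters as 18.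

2. Step 6.
- What may go wrong: the tertiary C2–O1 bond may ionise or eliminate on heating. The side-chain alkene may capture the unsaturated chromium centre. The sequence may stall before CO insertion.
- Fallback (from 1 back to 19): O1–C2 is forged by Tsuji–Trost asymmetric allylic etherification, and the pyran is closed by C4–C4a coupling.
- Geraniol 1 is converted (ClCO2Me, pyridine) into geranyl methyl carbonate F7.
- 2-Methylhydroquinone is silylated at the less hindered hydroxyl to 4-(tert-butyldimethylsilyloxy)-2-methylphenol F8. NBS then brominates it ortho to the free OH to give 2-bromo-4-(tert-butyldimethylsilyloxy)-6-methylphenol F9.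
- Pd2(dba)3·CHCl3 and the C2-symmetric DACH-phenyl diphosphine ligand join F9 to the tertiary terminus of the geranyl π-allyl unit. The ligand antipode is chosen for the R product, so C2 is catalyst-controlled. The product is the (R)-linalyl aryl ether F10.
- 9-BBN hydroborates the vinyl group to the borane F11. PdCl2(dppf)/K3PO4 then closes C4–C4a onto the aryl bromide to give 19.

3. Step 15.
- What may go wrong: the lithiated δ-silyloxy allylic sulfone may expel silyloxide by vinylogous β-elimination, or it may alkylate at its γ-carbon.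
- Fallback (from 21, using 24, back to 32): the carbinol is installed only after the coupling, so the carbanion has no leaving group within reach.
- Sulfone 24 is deprotonated (n-BuLi, THF, −78 °C) to lithiated prenyl sulfone F12 and alkylated with 21 to the sulfone F13.
- PdCl2(dppp)/LiEt3BH gives the desulfonylated silyl ether F14.
- SeO2/t-BuOOH followed by MnO2 oxidises the terminal (E)-methyl to the enal F15.
- Keck allylation with (R)-BINOL sets C9' in the homoallylic alcohol F16.
- Cross metathesis with 2-methylbut-2-ene gives the phenol-silylated sargachromanol C F17, and TBAF returns to 32.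

Further compounds
F1 | step 5 | (2R,3S)-3-(iodomethyl)-2-methyl-2-(4-methylpent-3-enyl)oxirane | CC(C)=CCC[C@@]1(C)O[C@@H]1CI
F2 | step 5 | (R)-linalool | CC(C)=CCC[C@@](C)(O)C=C
F3 | step 5 | 3,4-dibromo-5-methylphenol | Cc1cc(O)cc(Br)c1Br
F4 | step 5 | tert-butyl(3,4-dibromo-5-methylphenoxy)dimethylsilane | Cc1cc(O[Si](C)(C)C(C)(C)C)cc(Br)c1Br
F5 | step 5 | (3S)-1-(9-borabicyclo[3.3.1]nonan-9-yl)-3,7-dimethyloct-6-en-3-ol | CC(C)=CCC[C@@](C)(O)CCB1C2CCCC1CCC2
F6 | step 5 | (3R)-1-[2-bromo-5-(tert-butyldimethylsilyloxy)-3-methylphenyl]-3,7-dimethyloct-6-en-3-ol | CC(C)=CCC[C@@](C)(O)CCc1cc(O[Si](C)(C)C(C)(C)C)cc(C)c1Br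
F7 | step 6 | geranyl methyl carbonate | CC(C)=CCC/C(C)=C/COC(=O)OC
F8 | step 6 | 4-(tert-butyldimethylsilyloxy)-2-methylphenol | Cc1cc(O[Si](C)(C)C(C)(C)C)ccc1O
F9 | step 6 | 2-bromo-4-(tert-butyldimethylsilyloxy)-6-methylphenol | Cc1cc(O[Si](C)(C)C(C)(C)C)cc(Br)c1O
F10 | step 6 | {3-bromo-4-[(3R)-3,7-dimethylocta-1,6-dien-3-yloxy]-5-methylphenoxy}(tert-butyl)dimethylsilane | C=C[C@@](C)(CCC=C(C)C)Oc1c(C)cc(O[Si](C)(C)C(C)(C)C)cc1Br
F11 | step 6 | 9-BBN adduct of F10 at the terminal vinyl carbon | CC(C)=CCC[C@](C)(CCB1C2CCCC1CCC2)Oc1c(C)cc(O[Si](C)(C)C(C)(C)C)cc1Br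
F12 | step 15 | α-lithiated (3-methylbut-2-enyl) phenyl sulfone | [Li]C(C=C(C)C)S(=O)(=O)c1ccccc1
F13 | step 15 | (2R)-6-(TBSO)-2-[(3E)-4,8-dimethyl-6-(phenylsulfonyl)nona-3,7-dienyl]-2,8-dimethylchroman | CC(C)=CC(C/C(C)=C/CC[C@]1(C)CCc2cc(O[Si](C)(C)C(C)(C)C)cc(C)c2O1)S(=O)(=O)c1ccccc1
F14 | step 15 | (2R)-6-(TBSO)-2-[(3E)-4,8-dimethylnona-3,7-dienyl]-2,8-dimethylchroman | CC(C)=CCC/C(C)=C/CC[C@]1(C)CCc2cc(O[Si](C)(C)C(C)(C)C)cc(C)c2O1
F15 | step 15 | (2E,6E)-9-[(2R)-6-(TBSO)-2,8-dimethylchroman-2-yl]-2,6-dimethylnona-2,6-dienal | O=C/C(C)=C/CC/C(C)=C/CC[C@]1(C)CCc2cc(O[Si](C)(C)C(C)(C)C)cc(C)c2O1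
F16 | step 15 | (4R,5E,9E)-12-[(2R)-6-(TBSO)-2,8-dimethylchroman-2-yl]-5,9-dimethyldodeca-1,5,9-trien-4-ol | C=CC[C@@H](O)/C(C)=C/CC/C(C)=C/CC[C@]1(C)CCc2cc(O[Si](C)(C)C(C)(C)C)cc(C)c2O1
F17 | step 15 | 6-O-(tert-butyldimethylsilyl)sargachromanol C | CC(C)=CC[C@@H](O)/C(C)=C/CC/C(C)=C/CC[C@]1(C)CCc2cc(O[Si](C)(C)C(C)(C)C)cc(C)c2O1
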